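**Assumption:** the SMILES is taken literally, i.e. the (1R,2R,3R)-indane with H-1, H-2 and H-3 on the same face (all-cis), and the four benzyl-protected building blocks named as starting materials are bought as such.

## Retrosynthetic overview

1. Target ⇐ hexabenzyl 3-aroyl-1,2-diaryl-1H-indene carrying one stereocentre (C3 of the target). A single final H2/Pd operation removes six benzyl groups and saturates the tetrasubstituted enone anti to the C3 aryl, which creates C1 and C2 all-cis (key step).
2. Indenyl aryl ketone ⇐ indenyl triflate + aryl stannane + CO (base-free carbonylative Stille coupling).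
3. Indenyl triflate ⇐ trans-2,3-diarylindanone ⇐ (R)-3-arylindanone + aryl bromide (palladium α-arylation).
4. (R)-3-Arylindanone ⇐ 2′-bromochalcone (asymmetric reductive Heck cyclisation) ⇐ bromoacetophenone + aldehyde (Claisen–Schmidt).
5. Ring order: the four benzene rings are bought; the five-membered ring is the only ring made (step 3, which also sets the controlling stereocentre); C1 and C2 are set last.

## Route

**Step 1**
Reactants: 1 1-[3,5-bis(benzyloxy)phenyl]ethan-1-one
Product: 2 1-[3,5-bis(benzyloxy)-2-bromophenyl]ethan-1-one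
Conditions: NBS (1.05 equiv), MeCN, 0 °C to rt, dark
Reagents that add atoms: N-bromosuccinimide, O=C1CCC(=O)N1Br
Why: Electrophilic aromatic bromination goes to C2 (para to one benzyloxy group and ortho to the other) in preference to the more crowded C4 between the two benzyloxy groups, and the benzyl ethers and the methyl ketone are inert to NBS in MeCN.

**Step 2**
Reactants: 2 1-[3,5-bis(benzyloxy)-2-bromophenyl]ethan-1-one; 3 4-(benzyloxy)benzaldehyde
Product: 4 (2E)-1-[3,5-bis(benzyloxy)-2-bromophenyl]-3-[4-(benzyloxy)phenyl]prop-2-en-1-one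
Conditions: KOH (aq, cat.), EtOH–THF, rt, 16 h
Reagents that add atoms: none
Why: Claisen–Schmidt aldol condensation in which the non-enolisable aldehyde can only be the acceptor and E1cB dehydration gives the (E)-chalcone.

**Step 3**
Reactants: 4 (2E)-1-[3,5-bis(benzyloxy)-2-bromophenyl]-3-[4-(benzyloxy)phenyl]prop-2-en-1-one
Product: 5 (3R)-4,6-bis(benzyloxy)-3-[4-(benzyloxy)phenyl]-2,3-dihydro-1H-inden-1-one
Conditions: Pd(OAc)2 (5 mol %), 3,5-Xyl-MeO-BIPHEP (6 mol %, the antipode that gives 3R), HCO2Na (1.5 equiv, slow addition), ethylene glycol–DMF, 80 °C; recrystallise to >99% ee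
Reagents that add atoms: none
Why: Asymmetric intramolecular reductive Heck reaction, in which oxidative addition of the aryl bromide, enantio-determining carbopalladation of the enone β-carbon inside the chiral bisphosphine pocket and formate-driven release of the palladium enolate close the five-membered ring and set C3 (the ligand antipode giving R is fixed on the first run by chiral HPLC and rotation).

**Step 4**
Reactants: 5 (3R)-4,6-bis(benzyloxy)-3-[4-(benzyloxy)phenyl]-2,3-dihydro-1H-inden-1-one; 6 1,3-bis(benzyloxy)-5-bromobenzene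
Product: 7 (2R,3R)-4,6-bis(benzyloxy)-2-[3,5-bis(benzyloxy)phenyl]-3-[4-(benzyloxy)phenyl]-2,3-dihydro-1H-inden-1-one (trans)
Conditions: Pd(OAc)2 (3 mol %), XPhos (6 mol %), NaOtBu (2.2 equiv), toluene, 70 °C; aq NH4Cl
Reagents that add atoms: none
Why: Buchwald–Hartwig-type palladium-catalysed ketone α-arylation through the sodium enolate, in which only C2 can be arylated, the non-acidic C3–H stereocentre is untouched and equilibration through the product enolate gives the trans isomer (the C2 configuration is erased in the next step anyway).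

**Step 5**
Reactants: 7 (2R,3R)-4,6-bis(benzyloxy)-2-[3,5-bis(benzyloxy)phenyl]-3-[4-(benzyloxy)phenyl]-2,3-dihydro-1H-inden-1-one
Product: 9 (1R)-5,7-bis(benzyloxy)-2-[3,5-bis(benzyloxy)phenyl]-1-[4-(benzyloxy)phenyl]-1H-inden-3-yl trifluoromethanesulfonate, via potassium indenolate 8 (not isolated)
Conditions: KN(SiMe3)2 (0.98 equiv), THF, −78 °C, 30 min; cannulate into N-(5-chloropyridin-2-yl)triflimide (1.2 equiv), THF, −78 to −20 °C; pH 7 buffer
Reagents that add atoms: N-(5-chloropyridin-2-yl)-1,1,1-trifluoro-N-(trifluoromethylsulfonyl)methanesulfonamide (Comins' reagent), FC(F)(F)S(=O)(=O)N(c1ccc(Cl)cn1)S(=O)(=O)C(F)(F)F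
Why: Enolate O-sulfonylation (enol triflate formation) at the only α-position, in which the stabilised 2-aryl enolate is too weak a base to deprotonate the new doubly benzylic C1–H of the indene and the slight deficit of amide base plus inverse addition keep that single stereocentre intact.

**Step 6**
Reactants: 10 1-(benzyloxy)-4-bromobenzene
Product: 12 tributyl[4-(benzyloxy)phenyl]stannane, via aryllithium 11 (not isolated)
Conditions: n-BuLi (1.05 equiv), THF, −78 °C, 30 min; Bu3SnCl (1.1 equiv), −78 °C to rt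
Reagents that add atoms: tributyltin chloride, CCCC[Sn](Cl)(CCCC)CCCC
Why: Lithium–bromine exchange followed by stannylation of the aryllithium, with no stereocentre involved.

**Step 7**
Reactants: 9 (1R)-5,7-bis(benzyloxy)-2-[3,5-bis(benzyloxy)phenyl]-1-[4-(benzyloxy)phenyl]-1H-inden-3-yl trifluoromethanesulfonate; 12 tributyl[4-(benzyloxy)phenyl]stannane
Product: 13 [(1S)-5,7-bis(benzyloxy)-2-[3,5-bis(benzyloxy)phenyl]-1-[4-(benzyloxy)phenyl]-1H-inden-3-yl][4-(benzyloxy)phenyl]methanone
Conditions: CO (3 atm), Pd(PPh3)4 (5 mol %), LiCl (3 equiv), THF, 60 °C; neutral work-up (no amine, no fluoride)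
Reagents that add atoms: carbon monoxide, [C-]#[O+]
Why: Carbonylative Stille coupling, in which oxidative addition of the alkenyl triflate, fast CO insertion at the crowded alkenyl–palladium bond, aryl transfer from tin and reductive elimination give the aryl ketone without any base, so the acidic C1–H of the vinylogous ketone is not epimerised (the descriptor changes from R to S only because the priorities change).

**Step 8**
Reactants: 13 [(1S)-5,7-bis(benzyloxy)-2-[3,5-bis(benzyloxy)phenyl]-1-[4-(benzyloxy)phenyl]-1H-inden-3-yl][4-(benzyloxy)phenyl]methanone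
Product: 15 [(1R,2R,3R)-2-(3,5-dihydroxyphenyl)-4,6-dihydroxy-3-(4-hydroxyphenyl)-2,3-dihydro-1H-inden-1-yl](4-hydroxyphenyl)methanone (all-cis), via hexaphenol indenyl ketone 14 (not isolated)
Conditions: H2 (1 atm, raised to 4 atm only if 14 persists), 10% Pd/C, EtOAc–MeOH 1:1, AcOH (1 vol %), rt, LC–MS control; Celite, Sephadex LH-20 (MeOH)
Reagents that add atoms: none
Why: Heterogeneous hydrogenolysis and hydrogenation, in which the six O-benzyl groups fall first and the tetrasubstituted enone then takes up H2 by syn addition on the face opposite to the C3 aryl group (the face that already carries H-3), placing H-1, H-2 and H-3 on one side and giving the contra-thermodynamic all-cis (1R,2R,3R) array under kinetic control, while a 1,4-reduction and enol protonation pathway would deliver hydrogen to the same face for the same steric reason.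

## Compound list

1 | 1-[3,5-bis(benzyloxy)phenyl]ethan-1-one | CC(=O)c1cc(OCc2ccccc2)cc(OCc2ccccc2)c1 | starting material
2 | 1-[3,5-bis(benzyloxy)-2-bromophenyl]ethan-1-one | CC(=O)c1cc(OCc2ccccc2)cc(OCc2ccccc2)c1Br | intermediate
3 | 4-(benzyloxy)benzaldehyde | O=Cc1ccc(OCc2ccccc2)cc1 | starting material
4 | (2E)-1-[3,5-bis(benzyloxy)-2-bromophenyl]-3-[4-(benzyloxy)phenyl]prop-2-en-1-one | O=C(/C=C/c1ccc(OCc2ccccc2)cc1)c1cc(OCc2ccccc2)cc(OCc2ccccc2)c1Br | intermediate
5 | (3R)-4,6-bis(benzyloxy)-3-[4-(benzyloxy)phenyl]-2,3-dihydro-1H-inden-1-one | O=C1C[C@H](c2ccc(OCc3ccccc3)cc2)c2c(OCc3ccccc3)cc(OCc3ccccc3)cc21 | intermediate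
6 | 1,3-bis(benzyloxy)-5-bromobenzene | Brc1cc(OCc2ccccc2)cc(OCc2ccccc2)c1 | starting material
7 | (2R,3R)-4,6-bis(benzyloxy)-2-[3,5-bis(benzyloxy)phenyl]-3-[4-(benzyloxy)phenyl]-2,3-dihydro-1H-inden-1-one (trans) | O=C1[C@@H](c2cc(OCc3ccccc3)cc(OCc3ccccc3)c2)[C@H](c2ccc(OCc3ccccc3)cc2)c2c(OCc3ccccc3)cc(OCc3ccccc3)cc21 | intermediate
8 | potassium (1S)-5,7-bis(benzyloxy)-2-[3,5-bis(benzyloxy)phenyl]-1-[4-(benzyloxy)phenyl]-1H-inden-3-olate | [K+].[O-]C1=C(c2cc(OCc3ccccc3)cc(OCc3ccccc3)c2)[C@H](c2ccc(OCc3ccccc3)cc2)c2c(OCc3ccccc3)cc(OCc3ccccc3)cc12 | intermediate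
9 | (1R)-5,7-bis(benzyloxy)-2-[3,5-bis(benzyloxy)phenyl]-1-[4-(benzyloxy)phenyl]-1H-inden-3-yl trifluoromethanesulfonate | O=S(=O)(OC1=C(c2cc(OCc3ccccc3)cc(OCc3ccccc3)c2)[C@H](c2ccc(OCc3ccccc3)cc2)c2c(OCc3ccccc3)cc(OCc3ccccc3)cc12)C(F)(F)F | intermediate
10 | 1-(benzyloxy)-4-bromobenzene | Brc1ccc(OCc2ccccc2)cc1 | starting material
11 | [4-(benzyloxy)phenyl]lithium | [Li]c1ccc(OCc2ccccc2)cc1 | intermediate
12 | tributyl[4-(benzyloxy)phenyl]stannane | CCCC[Sn](CCCC)(CCCC)c1ccc(OCc2ccccc2)cc1 | intermediate
13 | [(1S)-5,7-bis(benzyloxy)-2-[3,5-bis(benzyloxy)phenyl]-1-[4-(benzyloxy)phenyl]-1H-inden-3-yl][4-(benzyloxy)phenyl]methanone | O=C(c1ccc(OCc2ccccc2)cc1)C1=C(c2cc(OCc3ccccc3)cc(OCc3ccccc3)c2)[C@H](c2ccc(OCc3ccccc3)cc2)c2c(OCc3ccccc3)cc(OCc3ccccc3)cc12 | intermediate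
14 | [(1S)-2-(3,5-dihydroxyphenyl)-5,7-dihydroxy-1-(4-hydroxyphenyl)-1H-inden-3-yl](4-hydroxyphenyl)methanone | O=C(c1ccc(O)cc1)C1=C(c2cc(O)cc(O)c2)[C@H](c2ccc(O)cc2)c2c(O)cc(O)cc12 | intermediate
15 | [(1R,2R,3R)-2-(3,5-dihydroxyphenyl)-4,6-dihydroxy-3-(4-hydroxyphenyl)-2,3-dihydro-1H-inden-1-yl](4-hydroxyphenyl)methanone (all-cis) | O=C(c1ccc(O)cc1)[C@H]1c2cc(O)cc(O)c2[C@@H](c2ccc(O)cc2)[C@H]1c1cc(O)cc(O)c1 | target

## Step count and risks

Total step count: 8. Longest linear sequence: 7 steps (steps 1, 2, 3, 4, 5, 7 and 8; step 6 is a one-step side branch).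

The three steps most likely to fail:

**Step 3.** The aryl bromide is electron-rich and flanked by a benzyloxy group, so oxidative addition may be slow. Hydrodebromination or transfer reduction of the enone can compete, and the ee is not assured for this substitution pattern. The fallback sets out from 4 and comes back at 5. The ring is closed without a hydride donor (Pd(OAc)2, PPh3, NaOAc, DMF, 110 °C), so that the palladium enolate ends by β-hydride elimination and gives the achiral 4,6-bis(benzyloxy)-3-[4-(benzyloxy)phenyl]-1H-inden-1-one F1; any indanone formed beside it is dehydrogenated with DDQ. C3 is then set by copper hydride asymmetric conjugate reduction (Cu(OAc)2, DTBM-SEGPHOS antipode giving 3R, (EtO)2MeSiH, t-BuOH, toluene, 0 °C), which gives 5. The stereocentre then comes from hydride delivery to a prochiral β,β-disubstituted enone and not from carbopalladation.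

**Step 7.** The triflate sits on a tetrasubstituted alkene between an aryl group and the ring, so acyl transfer may be slow and direct, CO-free coupling can compete. The fallback sets out from 9 and comes back at 13. A Nozaki–Hiyama–Kishi coupling of 9 with aldehyde 3 (CrCl2 4 equiv, NiCl2 2 mol %, DMF, rt) gives [(1S)-5,7-bis(benzyloxy)-2-[3,5-bis(benzyloxy)phenyl]-1-[4-(benzyloxy)phenyl]-1H-inden-3-yl][4-(benzyloxy)phenyl]methanol F2 as a mixture of carbinol epimers, which does not matter. Unbuffered Dess–Martin periodinane in CH2Cl2 then oxidises the doubly activated alcohol to 13. This path uses neither CO nor tin and stays neutral throughout.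

**Step 8.** The aryl ketone may be over-reduced while the hindered alkene is forced, the reaction may stall at 14, or C1 may epimerise on the catalyst to the more stable 1,2-trans isomer. The fallback sets out from 13 and comes back at 15, and it separates the two events. Homogeneous hydrogenation with [Ir(cod)(PCy3)(py)]PF6 (5 mol %) and H2 in CH2Cl2 saturates the alkene on the same face, guided by the ketone oxygen, and leaves the benzyl ethers and the ketone alone. It gives [(1R,2R,3R)-4,6-bis(benzyloxy)-2-[3,5-bis(benzyloxy)phenyl]-3-[4-(benzyloxy)phenyl]-2,3-dihydro-1H-inden-1-yl][4-(benzyloxy)phenyl]methanone F3. Non-reductive debenzylation with BCl3 and pentamethylbenzene in CH2Cl2 at −78 °C then gives 15 without any hydrogenation catalyst near the ketone.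

## Further compounds

F1 | step 3 | 4,6-bis(benzyloxy)-3-[4-(benzyloxy)phenyl]-1H-inden-1-one | O=C1C=C(c2ccc(OCc3ccccc3)cc2)c2c(OCc3ccccc3)cc(OCc3ccccc3)cc21
F2 | step 7 | [(1S)-5,7-bis(benzyloxy)-2-[3,5-bis(benzyloxy)phenyl]-1-[4-(benzyloxy)phenyl]-1H-inden-3-yl][4-(benzyloxy)phenyl]methanol (carbinol epimers) | OC(c1ccc(OCc2ccccc2)cc1)C1=C(c2cc(OCc3ccccc3)cc(OCc3ccccc3)c2)[C@H](c2ccc(OCc3ccccc3)cc2)c2c(OCc3ccccc3)cc(OCc3ccccc3)cc12
F3 | step 8 | [(1R,2R,3R)-4,6-bis(benzyloxy)-2-[3,5-bis(benzyloxy)phenyl]-3-[4-(benzyloxy)phenyl]-2,3-dihydro-1H-inden-1-yl][4-(benzyloxy)phenyl]methanone (all-cis) | O=C(c1ccc(OCc2ccccc2)cc1)[C@H]1c2cc(OCc3ccccc3)cc(OCc3ccccc3)c2[C@@H](c2ccc(OCc3ccccc3)cc2)[C@H]1c1cc(OCc2ccccc2)cc(OCc2ccccc2)c1
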